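**Strategy.** The flavanone is opened to a chalcone made from a diprenylated acetophenone and a dihydrobenzofuran aldehyde. Everything rests on building that 2,3-dihydrobenzofuran (ring atoms O1, C2, C3, C3a, C7a) from a diarylmethane and an aldehyde. The key step exploits that C7a lies ortho to the doubly benzylic C3 and para to C5, the later flavanone-bearing carbon, which carries a nitrile. A homochiral p-tolylsulfinyl group on C7a acidifies C3, steers the lithium carbanion onto 4-(methoxymethoxy)benzaldehyde (bond C3–C2) and is then displaced by the new alkoxide (bond O1–C7a). One operation closes the furan ring, sets both of its stereocenters and sheds the auxiliary; the precursor is an ortho-sulfinyl diarylmethane.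

Key step: step 7

Assumption: the sense of induction of the sulfinyl group in step 7 (chelate model) is predicted, not known for these substrates; if it proves opposite, the enantiomeric sulfinate ester would be used. In step 12, the pseudo-enantiomer of the cinchona catalyst that gives the (2S) product is chosen by trial.

Step 1
Reactants: 1 3,5-dihydroxybenzyl alcohol
Product: 2 [3,5-bis(methoxymethoxy)phenyl]methanol
Conditions: MOMCl (2.2 equiv), K2CO3, acetone, 0 → 25 °C
Reagents that add atoms: chloromethyl methyl ether, COCCl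
Why: Phenoxide O-alkylation; K2CO3 deprotonates only the two phenols, so the benzylic alcohol should stay free.

Step 2
Reactants: 2 [3,5-bis(methoxymethoxy)phenyl]methanol
Product: 3 1-(bromomethyl)-3,5-bis(methoxymethoxy)benzene
Conditions: CBr4, PPh3, CH2Cl2, 0 °C
Reagents that add atoms: carbon tetrabromide, BrC(Br)(Br)Br
Why: Appel reaction; the neutral phosphonium conditions convert the primary benzylic alcohol to the bromide without harming the acid-labile acetals.

Step 3
Reactants: 4 4-bromo-2-hydroxybenzonitrile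
Product: 5 4-bromo-2-hydroxy-5-iodobenzonitrile
Conditions: N-iodosuccinimide, TsOH (cat.), MeCN, 25 °C
Reagents that add atoms: N-iodosuccinimide, O=C1CCC(=O)N1I
Why: Electrophilic aromatic iodination directed para to the hydroxyl group, the ortho position between OH and Br being hindered.

Step 4
Reactants: 5 4-bromo-2-hydroxy-5-iodobenzonitrile
Product: 6 4-bromo-5-iodo-2-(methoxymethoxy)benzonitrile
Conditions: MOMCl, i-Pr2NEt, CH2Cl2, 0 → 25 °C
Reagents that add atoms: chloromethyl methyl ether, COCCl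
Why: O-alkylation of the acidic cyanophenol gives the methoxymethyl ether needed for the organometallic steps.

Step 5
Reactants: 3 1-(bromomethyl)-3,5-bis(methoxymethoxy)benzene; 6 4-bromo-5-iodo-2-(methoxymethoxy)benzonitrile
Product: 8 4-bromo-5-{[3,5-bis(methoxymethoxy)phenyl]methyl}-2-(methoxymethoxy)benzonitrile, via benzylic zinc bromide 7 (not isolated)
Conditions: Zn, LiCl, THF, 25 °C; then 6, Pd(PPh3)4 (3 mol %), THF, 25 °C
Reagents that add atoms: none
Why: Negishi coupling of a benzylic zinc reagent; oxidative addition of zerovalent palladium into the C–I bond should be much faster than into the C–Br bond at 25 °C.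

Step 6
Reactants: 8 4-bromo-5-{[3,5-bis(methoxymethoxy)phenyl]methyl}-2-(methoxymethoxy)benzonitrile; 9 (1S,2R,5S)-menthyl (R)-4-methylbenzenesulfinate
Product: 11 5-{[3,5-bis(methoxymethoxy)phenyl]methyl}-2-(methoxymethoxy)-4-[(R)-4-methylbenzenesulfinyl]benzonitrile, via arylmagnesium chloride 10 (not isolated)
Conditions: i-PrMgCl·LiCl, THF, −20 °C; then 9, −20 → 0 °C
Reagents that add atoms: none
Why: Bromine–magnesium exchange that the nitrile tolerates at low temperature, then Andersen sulfoxide synthesis, in which the arylmagnesium displaces mentholate with inversion at sulfur and so fixes the (R)-sulfur stereocenter.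

Step 7
Reactants: 11 5-{[3,5-bis(methoxymethoxy)phenyl]methyl}-2-(methoxymethoxy)-4-[(R)-4-methylbenzenesulfinyl]benzonitrile; 12 4-(methoxymethoxy)benzaldehyde
Product: 15 (2R,3R)-3-[3,5-bis(methoxymethoxy)phenyl]-6-(methoxymethoxy)-2-[4-(methoxymethoxy)phenyl]-2,3-dihydro-1-benzofuran-5-carbonitrile, via benzylic lithium compound 13 (not isolated), via lithium alkoxide 14 (not isolated)
Conditions: LiN(i-Pr)2 (1.2 equiv), THF, −78 °C; then 12, −78 °C; then DMPU, −78 → 25 °C
Reagents that add atoms: none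
Why: Proposed new method: LiN(i-Pr)2 removes the doubly benzylic proton ortho to the sulfinyl group to give a lithium carbanion chelated by the sulfinyl oxygen, which adds to the aldehyde carbon (new C3–C2 bond); the resulting lithium alkoxide then attacks C7a, the ring carbon bearing sulfur and para to the nitrile, and expels p-toluenesulfenate (new O1–C7a bond). The closest known reaction types are the addition of ortho-sulfinyl benzyl carbanions to aldehydes and the displacement of an arylsulfinyl group from an arene by an alkoxide (SNAr), which have not been run in tandem on a diarylmethane. The furan ring closes by intramolecular ipso-SNAr (5-exo-trig with respect to the C7a=C7 bond) through a Meisenheimer intermediate stabilised by the para nitrile. C3 is controlled by the sulfur stereocenter: the aldehyde should enter on the lithium-bearing face, anti to the p-tolyl group, with the 3,5-bis(methoxymethoxy)phenyl group turned away from sulfur, which should give (3R) from the (R)-sulfoxide. C2 is set relative to C3 at ring closure, where the alkoxide with the two aryl groups anti should cyclise faster, helped by reversible addition, so that the 2,3-trans (2R,3R) isomer should prevail. The step needs deprotonation at the diarylmethane carbon rather than attack on the nitrile (secured by the acidity of the chelated position at −78 °C) and substitution at C7a rather than at the p-tolyl carbon (secured by the five-membered transition state and the para nitrile).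

Step 8
Reactants: 15 (2R,3R)-3-[3,5-bis(methoxymethoxy)phenyl]-6-(methoxymethoxy)-2-[4-(methoxymethoxy)phenyl]-2,3-dihydro-1-benzofuran-5-carbonitrile
Product: 16 (2R,3R)-3-[3,5-bis(methoxymethoxy)phenyl]-6-(methoxymethoxy)-2-[4-(methoxymethoxy)phenyl]-2,3-dihydro-1-benzofuran-5-carbaldehyde
Conditions: i-Bu2AlH, toluene, −78 → 0 °C; then aq. citric acid, 0 °C
Reagents that add atoms: water, O
Why: Partial reduction of the nitrile by i-Bu2AlH to the N-aluminio imine, hydrolysed on work-up to the aldehyde; the ring stereocenters are not involved.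

Step 9
Reactants: 17 2,4,6-trihydroxyacetophenone; 18 1-bromo-3-methylbut-2-ene
Product: 19 1-[2,4,6-trihydroxy-3,5-bis(3-methylbut-2-en-1-yl)phenyl]ethanone
Conditions: 18 (2.2 equiv), 10% aq. KOH, 0 → 25 °C
Reagents that add atoms: none
Why: C-alkylation of the phloroglucinol-type phenoxide (double C-prenylation) at the two free ring positions.

Step 10
Reactants: 19 1-[2,4,6-trihydroxy-3,5-bis(3-methylbut-2-en-1-yl)phenyl]ethanone
Product: 20 1-[2-hydroxy-4,6-bis(methoxymethoxy)-3,5-bis(3-methylbut-2-en-1-yl)phenyl]ethanone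
Conditions: MOMCl (2.2 equiv), i-Pr2NEt, CH2Cl2, 0 → 25 °C
Reagents that add atoms: chloromethyl methyl ether, COCCl
Why: O-alkylation of the two more reactive phenols; the third should be held back by its hydrogen bond to the acetyl carbonyl.

Step 11
Reactants: 16 (2R,3R)-3-[3,5-bis(methoxymethoxy)phenyl]-6-(methoxymethoxy)-2-[4-(methoxymethoxy)phenyl]-2,3-dihydro-1-benzofuran-5-carbaldehyde; 20 1-[2-hydroxy-4,6-bis(methoxymethoxy)-3,5-bis(3-methylbut-2-en-1-yl)phenyl]ethanone
Product: 21 (E)-3-{(2R,3R)-3-[3,5-bis(methoxymethoxy)phenyl]-6-(methoxymethoxy)-2-[4-(methoxymethoxy)phenyl]-2,3-dihydro-1-benzofuran-5-yl}-1-[2-hydroxy-4,6-bis(methoxymethoxy)-3,5-bis(3-methylbut-2-en-1-yl)phenyl]prop-2-en-1-one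
Conditions: KOH, EtOH–H2O, 25 °C
Reagents that add atoms: none
Why: Claisen–Schmidt aldol condensation; the methyl ketone enolate adds to the non-enolisable aldehyde and E1cB dehydration should give the (E)-enone.

Step 12
Reactants: 21 the (E)-chalcone of step 11
Product: 22 (2S)-2-{(2R,3R)-3-[3,5-bis(methoxymethoxy)phenyl]-6-(methoxymethoxy)-2-[4-(methoxymethoxy)phenyl]-2,3-dihydro-1-benzofuran-5-yl}-5,7-bis(methoxymethoxy)-6,8-bis(3-methylbut-2-en-1-yl)-2,3-dihydro-4H-chromen-4-one
Conditions: N-[3,5-bis(trifluoromethyl)phenyl]thiourea of 9-amino-9-deoxy-epi-quinine or 9-amino-9-deoxy-epi-quinidine (10 mol %, whichever of the two pseudo-enantiomers delivers the (2S)-flavanone), toluene, 0 °C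
Reagents that add atoms: none
Why: Organocatalytic asymmetric intramolecular oxa-Michael addition (6-endo-trig cyclisation of the 2′-hydroxychalcone); the thiourea binds the enone carbonyl and the quinuclidine the phenol, so the phenoxide should add to one face of the β-carbon and set (2S).

Step 13
Reactants: 22 the hexakis(methoxymethyl) ether of step 12
Product: 23 (2S)-2-[(2R,3R)-3-(3,5-dihydroxyphenyl)-6-hydroxy-2-(4-hydroxyphenyl)-2,3-dihydro-1-benzofuran-5-yl]-5,7-dihydroxy-6,8-bis(3-methylbut-2-en-1-yl)-2,3-dihydro-4H-chromen-4-one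
Conditions: 3 M aq. HCl, MeOH, 40 °C
Reagents that add atoms: none
Why: Acid-catalysed transacetalisation to methanol should remove all six methoxymethyl groups under conditions mild enough for the prenyl groups and the three stereocenters.

**Compound list**

1 | 3,5-dihydroxybenzyl alcohol | OCc1cc(O)cc(O)c1 | starting material
2 | [3,5-bis(methoxymethoxy)phenyl]methanol | OCc1cc(OCOC)cc(OCOC)c1 | intermediate
3 | 1-(bromomethyl)-3,5-bis(methoxymethoxy)benzene | BrCc1cc(OCOC)cc(OCOC)c1 | intermediate
4 | 4-bromo-2-hydroxybenzonitrile | N#Cc1ccc(Br)cc1O | starting material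
5 | 4-bromo-2-hydroxy-5-iodobenzonitrile | N#Cc1cc(I)c(Br)cc1O | intermediate
6 | 4-bromo-5-iodo-2-(methoxymethoxy)benzonitrile | N#Cc1cc(I)c(Br)cc1OCOC | intermediate
7 | [3,5-bis(methoxymethoxy)benzyl]zinc bromide (not isolated) | Br[Zn]Cc1cc(OCOC)cc(OCOC)c1 | intermediate
8 | 4-bromo-5-{[3,5-bis(methoxymethoxy)phenyl]methyl}-2-(methoxymethoxy)benzonitrile | N#Cc1cc(Cc2cc(OCOC)cc(OCOC)c2)c(Br)cc1OCOC | intermediate
9 | (1S,2R,5S)-2-isopropyl-5-methylcyclohexyl (R)-4-methylbenzenesulfinate, (+)-menthyl (R)-p-toluenesulfinate | CC(C)[C@H]1CC[C@H](C)C[C@@H]1O[S@@](=O)c1ccc(C)cc1 | starting material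
10 | {2-[3,5-bis(methoxymethoxy)benzyl]-4-cyano-5-(methoxymethoxy)phenyl}magnesium chloride (not isolated) | N#Cc1cc(Cc2cc(OCOC)cc(OCOC)c2)c([Mg]Cl)cc1OCOC | intermediate
11 | 5-{[3,5-bis(methoxymethoxy)phenyl]methyl}-2-(methoxymethoxy)-4-[(R)-4-methylbenzenesulfinyl]benzonitrile | Cc1ccc(cc1)[S@@](=O)c1cc(OCOC)c(C#N)cc1Cc1cc(OCOC)cc(OCOC)c1 | intermediate
12 | 4-(methoxymethoxy)benzaldehyde | O=Cc1ccc(OCOC)cc1 | starting material
13 | [3,5-bis(methoxymethoxy)phenyl]{5-cyano-4-(methoxymethoxy)-2-[(R)-4-methylbenzenesulfinyl]phenyl}methyllithium (not isolated) | [Li]C(c1cc(OCOC)cc(OCOC)c1)c1cc(C#N)c(OCOC)cc1[S@](=O)c1ccc(C)cc1 | intermediate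
14 | lithium (1R,2R)-2-[3,5-bis(methoxymethoxy)phenyl]-2-{5-cyano-4-(methoxymethoxy)-2-[(R)-4-methylbenzenesulfinyl]phenyl}-1-[4-(methoxymethoxy)phenyl]ethan-1-olate (not isolated) | [Li]O[C@@H](c1ccc(OCOC)cc1)[C@@H](c1cc(C#N)c(OCOC)cc1[S@](=O)c1ccc(C)cc1)c1cc(OCOC)cc(OCOC)c1 | intermediate
15 | (2R,3R)-3-[3,5-bis(methoxymethoxy)phenyl]-6-(methoxymethoxy)-2-[4-(methoxymethoxy)phenyl]-2,3-dihydro-1-benzofuran-5-carbonitrile | N#Cc1cc2c(cc1OCOC)O[C@@H](c1ccc(OCOC)cc1)[C@@H]2c1cc(OCOC)cc(OCOC)c1 | intermediate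
16 | (2R,3R)-3-[3,5-bis(methoxymethoxy)phenyl]-6-(methoxymethoxy)-2-[4-(methoxymethoxy)phenyl]-2,3-dihydro-1-benzofuran-5-carbaldehyde | O=Cc1cc2c(cc1OCOC)O[C@@H](c1ccc(OCOC)cc1)[C@@H]2c1cc(OCOC)cc(OCOC)c1 | intermediate
17 | 2,4,6-trihydroxyacetophenone | CC(=O)c1c(O)cc(O)cc1O | starting material
18 | 1-bromo-3-methylbut-2-ene (prenyl bromide) | CC(C)=CCBr | starting material
19 | 1-[2,4,6-trihydroxy-3,5-bis(3-methylbut-2-en-1-yl)phenyl]ethanone | CC(=O)c1c(O)c(CC=C(C)C)c(O)c(CC=C(C)C)c1O | intermediate
20 | 1-[2-hydroxy-4,6-bis(methoxymethoxy)-3,5-bis(3-methylbut-2-en-1-yl)phenyl]ethanone | CC(=O)c1c(O)c(CC=C(C)C)c(OCOC)c(CC=C(C)C)c1OCOC | intermediate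
21 | (E)-3-{(2R,3R)-3-[3,5-bis(methoxymethoxy)phenyl]-6-(methoxymethoxy)-2-[4-(methoxymethoxy)phenyl]-2,3-dihydro-1-benzofuran-5-yl}-1-[2-hydroxy-4,6-bis(methoxymethoxy)-3,5-bis(3-methylbut-2-en-1-yl)phenyl]prop-2-en-1-one | O=C(/C=C/c1cc2c(cc1OCOC)O[C@@H](c1ccc(OCOC)cc1)[C@@H]2c1cc(OCOC)cc(OCOC)c1)c1c(O)c(CC=C(C)C)c(OCOC)c(CC=C(C)C)c1OCOC | intermediate
22 | (2S)-2-{(2R,3R)-3-[3,5-bis(methoxymethoxy)phenyl]-6-(methoxymethoxy)-2-[4-(methoxymethoxy)phenyl]-2,3-dihydro-1-benzofuran-5-yl}-5,7-bis(methoxymethoxy)-6,8-bis(3-methylbut-2-en-1-yl)-2,3-dihydro-4H-chromen-4-one | CC(C)=CCc1c(OCOC)c(CC=C(C)C)c2c(c1OCOC)C(=O)C[C@@H](c1cc3c(cc1OCOC)O[C@@H](c1ccc(OCOC)cc1)[C@@H]3c1cc(OCOC)cc(OCOC)c1)O2 | intermediate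
23 | (2S)-2-[(2R,3R)-3-(3,5-dihydroxyphenyl)-6-hydroxy-2-(4-hydroxyphenyl)-2,3-dihydro-1-benzofuran-5-yl]-5,7-dihydroxy-6,8-bis(3-methylbut-2-en-1-yl)-2,3-dihydro-4H-chromen-4-one | CC(C)=CCc1c(O)c(CC=C(C)C)c2c(c1O)C(=O)C[C@@H](c1cc3c(cc1O)O[C@@H](c1ccc(O)cc1)[C@@H]3c1cc(O)cc(O)c1)O2 | target

**Count.** Total steps: 13. Longest linear sequence: 9 steps (steps 3, 4, 5, 6, 7, 8, 11, 12, 13).

**Steps most likely to fail**

Step 7 (proposed new method). On warming, the lithium alkoxide may revert to carbanion and aldehyde, or displacement of the sulfinyl group may be too slow; facial control would then erode or the ring would not close. Competing ring lithiation between the sulfinyl and methoxymethoxy groups is a further risk. The fallback uses known chemistry and sets out from 11 and 12. The carbanion addition is run alone (LiN(i-Pr)2, THF, −78 °C, then 12, quench with aq. NH4Cl at −78 °C) to give 5-{(1R,2R)-1-[3,5-bis(methoxymethoxy)phenyl]-2-hydroxy-2-[4-(methoxymethoxy)phenyl]ethyl}-2-(methoxymethoxy)-4-[(R)-4-methylbenzenesulfinyl]benzonitrile F1. Oxidation at sulfur with mCPBA (CH2Cl2, 0 °C) should give the corresponding 4-(4-methylbenzenesulfonyl)benzonitrile F2. NaH in DMF (0 → 25 °C) should then close the ring by intramolecular SNAr, with p-toluenesulfinate as nucleofuge para to the nitrile. The route is rejoined at 15.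

Step 12. Facial selectivity may be poor on this crowded, electron-rich chalcone, and reversible ring opening may erode the new stereocenter. The fallback sets out from 21. Non-selective cyclisation (NaOAc, EtOH, 78 °C) should give 22 together with its (2R)-epimer F3. The two diastereomers are separated by chromatography, and F3 is reopened to 21 with KOH in EtOH for another cycle. The route is rejoined at 22.

Step 9. Geminal dialkylation with loss of aromaticity and O-alkylation of the phenoxide may consume the material. The fallback sets out from 17 and replaces phenoxide alkylation by Friedel–Crafts alkylation of the neutral phenol with 2-methylbut-3-en-2-ol and BF3·OEt2 in dioxane at 25 °C. This should disfavour both side reactions; it makes no new compound and returns to the route at 19.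

**Further compounds**

F1 | step 7 | 5-{(1R,2R)-1-[3,5-bis(methoxymethoxy)phenyl]-2-hydroxy-2-[4-(methoxymethoxy)phenyl]ethyl}-2-(methoxymethoxy)-4-[(R)-4-methylbenzenesulfinyl]benzonitrile | O[C@@H](c1ccc(OCOC)cc1)[C@@H](c1cc(C#N)c(OCOC)cc1[S@](=O)c1ccc(C)cc1)c1cc(OCOC)cc(OCOC)c1
F2 | step 7 | 5-{(1R,2R)-1-[3,5-bis(methoxymethoxy)phenyl]-2-hydroxy-2-[4-(methoxymethoxy)phenyl]ethyl}-2-(methoxymethoxy)-4-(4-methylbenzenesulfonyl)benzonitrile | O[C@@H](c1ccc(OCOC)cc1)[C@@H](c1cc(C#N)c(OCOC)cc1S(=O)(=O)c1ccc(C)cc1)c1cc(OCOC)cc(OCOC)c1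
F3 | step 12 | (2R)-2-{(2R,3R)-3-[3,5-bis(methoxymethoxy)phenyl]-6-(methoxymethoxy)-2-[4-(methoxymethoxy)phenyl]-2,3-dihydro-1-benzofuran-5-yl}-5,7-bis(methoxymethoxy)-6,8-bis(3-methylbut-2-en-1-yl)-2,3-dihydro-4H-chromen-4-one | CC(C)=CCc1c(OCOC)c(CC=C(C)C)c2c(c1OCOC)C(=O)C[C@H](c1cc3c(cc1OCOC)O[C@@H](c1ccc(OCOC)cc1)[C@@H]3c1cc(OCOC)cc(OCOC)c1)O2
F0 | step 9 | none | none
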